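The runs are simulated with constants of no real substance, noise included.

Start with an easy step: count halvings, one hand at a time.

the same everywhere: left-handed substrate 2.0 × 10⁻⁴ M; right-handed substrate 2.0 × 10⁻⁴ M; racemization catalyst 5 mol%; impurity 3.4 µM
- east: reagent 2.8 equiv; run made earlier
- south-east: reagent 8.6 equiv; run made earlier
- Monday's: reagent 2.50 equiv; time 2.5 min
- Thursday's: reagent 7.50 equiv; time 2.5 min

| run | time / s | right-handed substrate / % | left-handed substrate / % | left-handed product / % |
|---|---|---|---|---|
| east | 10.0 | 45.9 | 31.3 | 18.7 |
| east | 12.0 | 44.9 | 29.8 | 21.4 |
| east | 20.0 | 41.9 | 20.6 | 29.8 |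
| east | 40.0 | 36.0 | 10.1 | 39.9 |
| east | 80.0 | 28.3 | 2.7 | 47.6 |
| south-east | 10.0 | 37.7 | 11.7 | 38.6 |
| south-east | 20.0 | 29.7 | 2.6 | 46.4 |
| south-east | 40.0 | 16.7 | 0 | 49.9 |
| south-east | 50.0 | 13.6 | 0 | 50.0 |
| south-east | 80.0 | 7.7 | 0 | 50.2 |

(standard deviation of a reading: 0.5 percentage points)

* the winner by excess of right-handed substrate over left-handed substrate among what is left of the two; "neither" if no more than 2 percentage points parts them (Monday's / Thursday's / neither)
* excess of right-handed substrate over left-handed substrate among what is left of the two at the end, Monday's
* excess of right-handed substrate over left-handed substrate among what is left of the two at the end, Thursday's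

- reagent is single-handed; left-handed substrate and right-handed substrate are mirror images of each other, charged as a racemate, each of them at the stated concentration
- an excess is below zero if the other one leads
- the handed part of reagent does not stay in what it makes, so the products of the two hands are mirror images too

1. **Ratio.** Both hands meet the same reagent. For each hand, take the logarithm of its charge over what remains, then divide the left-hand figure by the right-hand one. The south-east run at 10.0 s gives 5.14. This is s, the left-hand half-lives passed per right-hand half-life, or selectivity factor. The east run, with 2.8 equiv of reagent, reads 5.02 at 20.0 s. If right-handed substrate stands at fraction f of its charge, left-handed substrate stands at f^s. The excess is then (f − f^s)/(f + f^s).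

2. **Catalyst.** By hand, it would refill the left-handed substrate. But in the east run, left-handed substrate plus left-handed product reads 50.0% at 10.0 s and 50.3% at 80.0 s. So I leave it out of my count.

3. **Reagent.** Equivalents count on left-handed substrate, and that hand takes one equivalent. I hold the remainder constant, a pseudo-first-order view, although it falls further. The south-east run at 50.0 s then gives a right-hand constant of 17.1 /M/s. The right-hand half-life is 135 s for Monday's and 31.1 s for Thursday's.

4. **Time.** 2.5 min holds 1.11 right-hand half-lives on Monday's and 4.82 on Thursday's. So f is 46.3% and 3.54%. My excesses are 92.1% for Monday's and >99.9% for Thursday's.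

5. **Forecast.** It names Thursday's, with 96% (94% to 97.5%) for Monday's and 100% (99.5% to 100%) for Thursday's. Its grounds for Monday's: “Right fraction is about 0.40 and left about 0.008”. My Monday's figure is lower.

Thursday's wins, with >99.9% against 90.9% for Monday's. Monday's right-handed substrate ends at 48% of its charge, where the forecast had a fraction of 0.40. Now use s: that 48% gives left-handed substrate at 2.21% of its charge, and Monday's flask holds 2.3%.

    2 racemization catalyst → spent catalyst A (k = 2500 /M/s)
    racemization catalyst + impurity → spent catalyst B (k = 4.50 × 10⁶ /M/s)
    racemization catalyst → spent catalyst C (k = 0.340 /s)
    reagent + right-handed substrate → right-handed product (k = 18.0 /M/s)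
    reagent + left-handed substrate → left-handed product (k = 92.0 /M/s)
    left-handed substrate + racemization catalyst ⇌ right-handed substrate + racemization catalyst, rate k6*[racemization catalyst]*[left-handed substrate] forward; the back reaction follows from the equilibrium constant (k = 350 /M/s)

Take Monday's flask with 1.00 equiv of reagent, where right-handed substrate ends at 81% of its charge. Then s gives left-handed substrate at 33.9% of its charge and an excess of 41.0%; the computed flask gives 34% and 40.9%.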